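## Structural features

The target is a flavan-3-ol: a chroman (aromatic ring A fused to the dihydropyran ring C) carrying a 3,4-dihydroxyphenyl group (ring B) at C2 and a hydroxyl at C3. Ring A is phloroglucinol-derived: its three oxygens are the ring oxygen O1 (on C8a), a free 5-OH, and O7, which is acylated by a 3,4,5-trihydroxybenzoyl (galloyl) unit. C2 (R) and C3 (S) are adjacent and are the only stereocentres; aryl and hydroxyl are trans and both equatorial on the half-chair of ring C. Fragile groups are the aryl ester at O7 (lost or moved by base, nucleophiles or hot acidic alcohols), the benzylic aryl ether C2–O1 (ionisable under acid because C2 is para to O4′ through ring B), and six free phenols including a catechol and a pyrogallol (air- and base-sensitive). The real difficulty is twofold: a single galloyl group must sit on O7 and not on O5, O3 or a ring B oxygen, and the trans C2/C3 pair must be set in the absolute sense. The key step uses the fact that C2 is bound to O1, benzylic to ring B and para to O4′ all at once, so in an open-chain 1,3-diarylpropan-2-ol ether the C2 methylene can be oxidised to an O4′-stabilised cation within six-membered reach of a ring A phenol oxygen. It also uses the local mirror plane of the open-chain ring A (a 4-acyloxy-2,6-dihydroxyphenyl group): O5 and O8a are equivalent before closure, so the gallate can be placed on the one unique oxygen and either phenol closes to the same chroman.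

## Logic of the disconnections

**18 from 17.** The six O–CH2Ph bonds (three on the galloyl ring, two on ring B, one at O3) are cut last. One kind of protecting group then falls in one neutral, reductive operation, and the sensitive hexaphenol needs no further chemistry. The gain is that every earlier intermediate is lipophilic and easy to purify. The demand is that hydrogenolysis spares the benzylic C2–O1 bond and the aryl ester.

**17 from 16.** O1–C2 is cut and two electrons and a proton are returned to C2. This is the one bond of ring C whose carbon end can be activated from a plain methylene. The gain is loss of ring C and of the C2 stereocentre: 16 has a single stereocentre and a symmetric ring A. 16 must be the (R) enantiomer; ring closure changes the C3 descriptor to S only because C2 gains oxygen and outranks C4, with no bond at C3 broken. The forward step must oxidise ring B and C2–H rather than ring A or the product, and must close trans to the C3 substituent.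

**16 from 14 (through 15).** The two phenolic O–CH2OMe bonds are cut. The phenols are needed free only for the ring closure, and the acetal groups are what directs the metalation that builds 10. The removal must spare the aryl ester and the benzyl ethers and must not alkylate the electron-rich ring A, which argues for a non-protic silyl triflate method.

**14 from 12 and 13.** The acyl–O7 bond is cut. At this stage O7 is the only free hydroxyl and ring A is still symmetric, so the regiochemistry of galloylation is settled by construction. The galloyl unit enters as a purchasable acid. The demand is a mild esterification of a phenol with an electron-rich benzoic acid.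

**12 from 11, and 11 from 10.** The O7–Si bond and the O3–CH2Ph bond are cut. Silicon on O7 is orthogonal to both acetal and benzyl; benzyl on O3 is a non-participating spectator in the oxidation and leaves in the last step. The alkylation must not desilylate the aryl silyl ether, and fluoride must free O7 alone.

**10 from 8 (through 9) and 5.** C4–C4a is cut. C4a lies between two acetal oxygens and is the most acidic ring position of 8, and C4 is the terminal carbon of an epoxide. The cut divides the molecule into two halves of similar size, with the stereocentre carried intact in 5. The demand is that a hindered, chelated aryllithium opens the epoxide at its CH2 terminus.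

**5 from 1 (through 3) and 2 (through 4).** The C2–C1′ bond and one epoxide C–O bond are cut. 2 is a three-carbon unit with the C3 stereocentre in place and two electrophilic termini used in turn: the epoxide carbon takes ring B, and the chloride-bearing carbon becomes the new epoxide terminus that later takes ring A. The organometallic must open the epoxide rather than displace chloride, since direct displacement would lead to the enantiomer.

**8 from 6 (through 7).** One O–Si and two O–CH2 bonds are cut. The single silyl group marks the future O7. Monosilylation of a threefold-symmetric triol is statistical; this is accepted at the first step on the cheapest material because the by-products are separable.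

## Other disconnections considered

**Alternative 1:** The cut is made on both sides of C3: C3–C4 and C2–C1′ are formed together around a vinylboron unit.
- **Forward step:** Vinyllithium A2 adds to the ring A benzylboronic ester A1. Pd(OAc)2 with a Mandyphos-type chiral bisphosphine then joins this adduct to the ring B aryl triflate A3. The arylpalladium species induces a 1,2-shift of the ring A benzyl group from boron to carbon (C3–C4), and reductive elimination forms C2–C1′, giving the secondary boronate A4.
- **Relation to the chosen route:** Oxidation of A4 with retention would give alcohol 10 itself. The alternative therefore replaces steps 1 and 3, not the ring closure.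
- **In its favour:** C3 is created by catalyst control from three achiral pieces in one operation, and the hindered aryllithium–epoxide opening of step 3 is avoided. On convergence it is the better plan. On access to either enantiomer it is the equal of the chosen plan, since both enantiomers of 2 are sold.
- **Against it here:** The migrating group is a 2,6-dioxygenated benzyl group, hindered and little explored in this role. The electron-rich triflate A3 is slow in oxidative addition. A1 needs about two operations from 8, A2 must be halide-free, and the ligand is costly. The enantiomeric purity would have to be earned by the catalyst, whereas 10 made from 2 inherits it.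
- **Comparison:** On structure both plans meet at 10. On mechanism this is catalyst control against chiral-pool control. On step economy it is one or two steps longer. It leaves C2 as a methylene, so it adds catalyst risk without removing the main risk of the chosen plan.

**Alternative 2:** The cut dismantles ring A: C4a–C8a, C5–C6 and C8–C8a.
- **Forward step:** Heating cyclobutenone A5 with the chiral siloxyalkyne A6 sets off four-electron ring opening, [2+2] addition to the ynol ether, a second ring opening, six-electron closure and tautomerisation. The product is phenol A7, with the free hydroxyl as the future O1, the silyloxy group at C5 and the 4-methoxybenzyloxy group at C7.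
- **Correction:** A7 with the side-chain configuration (2S,3S) is the threo (syn) isomer, not erythro. Threo is what an invertive closure at C2 (Mitsunobu after loss of the triethylsilyl group) needs for a 2,3-trans chroman; an erythro isomer would give the cis chroman by the same closure. The structure is kept and the label corrected.
- **In its favour:** The three ring A oxygens emerge chemically distinct through the regiochemistry of a pericyclic cascade. This is better than the chosen plan, which relies on a statistical monosilylation and on symmetry. C2 already carries oxygen, so ring C closes by a conventional substitution with no oxidant near free phenols; this too is better.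
- **Against it here:** A6 carries both stereocentres and a sensitive ynol silyl ether and needs a long synthesis. A5 is not an article of commerce. The thermal step must spare a benzylic silyl ether. Six further operations follow A7: desilylation, closure, removal of the 4-methoxybenzyl group, galloylation, desilylation and hydrogenolysis.
- **Comparison:** On structure it builds an aromatic ring that can be bought as 6. On mechanism it is predictable. On step economy it is clearly worse, probably beyond fifteen steps against nine. The final hydrogenolysis is equal in both.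

**Alternative 3:** The cut removes C3–C4 and O1–C2 together, so ring C is a [4+2] adduct.
- **Forward step:** A chiral BINOL-derived phosphoric acid dehydrates A8 to the ortho-quinone methide A9, which adds across the (E)-styrylsilane A10 to give the 2,3-trans chroman A11. The C3–Si bond is then oxidised to C3–O with retention (Tamao–Fleming).
- **In its favour:** Two ring bonds and both stereocentres are formed in one step, which is better per step than the chosen key step. The trans relationship is carried over from the (E)-alkene. Regiochemistry is doubly enforced, since benzylic and β-silyl stabilisation both place aryl at C2 and silicon at C3. No oxidant meets a free phenol.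
- **Against it here:**
  - A9 is unsubstituted at its methylene carbon, so it is very reactive and prone to oligomerise, and it offers the chiral acid little to discriminate; enantiocontrol is uncertain.
  - A stepwise path through the β-silyl cation can lose silicon instead of closing.
  - Converting the phenyldimethylsilyl group to hydroxyl needs electrophilic cleavage of Si–Ph (acid, or bromine or a mercury salt with peracid). The trioxygenated ring A and ring B would hardly tolerate this without ring substitution.
  - A8 needs three different oxygen substituents on ring A.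
  - The free 3-OH formed later must be protected before galloylation at O7.
- **Comparison:** Structurally it is more convergent. Mechanistically it is riskier at two points (enantiocontrol and C–Si oxidation). On step economy it is about equal or slightly worse, at roughly eleven to thirteen steps. The chosen plan takes C3 from 2 and asks its key step only for diastereocontrol.

Key step: step 8

Remarks on the chemistry:
- Flavan numbering (O1, C2, C3, C4, C4a–C8a, primed for ring B) is used for open-chain compounds as well.
- Assumption: 13 is bought as such; it is the perbenzylated form of gallic acid and an article of commerce.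

## Route

Step 1
Reactants: 1 4-bromo-1,2-bis(benzyloxy)benzene; 2 (R)-epichlorohydrin
Product: 5 (R)-2-[3,4-bis(benzyloxy)benzyl]oxirane, via arylmagnesium bromide 3 (not isolated), via chlorohydrin 4 (not isolated)
Conditions: Mg, THF, 45 °C; then 2, CuI (10 mol%), −40 → 0 °C; then aq NaOH, rt
Reagents that add atoms: none
Why: Copper-catalysed Grignard opening of a terminal epoxide: the arylcopper species attacks the unsubstituted epoxide carbon of 2 faster than it displaces chloride, so no bond at the stereocentre is broken and 4 keeps the configuration of 2; hydroxide then closes the new epoxide by intramolecular Williamson displacement of chloride (3-exo-tet), again without touching the stereocentre, which is (R) in 5.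

Step 2
Reactants: 6 phloroglucinol
Product: 8 [3,5-bis(methoxymethoxy)phenoxy]triisopropylsilane, via mono-silyl ether 7 (not isolated)
Conditions: TIPSCl (1.0 equiv), imidazole, DMF, 0 °C → rt; then i-Pr2NEt, MOMCl (excess), 0 °C → rt
Reagents that add atoms: chlorotriisopropylsilane CC(C)[Si](Cl)(C(C)C)C(C)C; chloromethyl methyl ether COCCl
Why: Statistical monosilylation of a threefold-symmetric triol followed by exhaustive O-alkylation of the remaining phenols; 7 should be the main component of a near-statistical mixture, and the tris(methoxymethyl) and bis-silyl by-products differ enough in polarity from 8 to be removed by chromatography; the bulky silyl group marks the future O7 and is orthogonal to acetal and benzyl.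

Step 3
Reactants: 8 [3,5-bis(methoxymethoxy)phenoxy]triisopropylsilane; 5 (R)-2-[3,4-bis(benzyloxy)benzyl]oxirane
Product: 10 (R)-1-[3,4-bis(benzyloxy)phenyl]-3-[2,6-bis(methoxymethoxy)-4-(triisopropylsilyloxy)phenyl]propan-2-ol, via aryllithium 9 (not isolated)
Conditions: 8, n-BuLi, THF, 0 °C; then 5, BF3·OEt2, −78 °C
Reagents that add atoms: none
Why: Directed ortho-metalation lithiates the ring position flanked by both methoxymethoxy groups (the hindered silyloxy group is a poor director); BF3 activation (Ganem-type epoxide opening) lets the chelated aryllithium attack 5 at the terminal CH2 at −78 °C, so the stereocentre is untouched and 10 is (R).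

Step 4
Reactants: 10 (R)-1-[3,4-bis(benzyloxy)phenyl]-3-[2,6-bis(methoxymethoxy)-4-(triisopropylsilyloxy)phenyl]propan-2-ol
Product: 11 (R)-{4-[2-(benzyloxy)-3-(3,4-bis(benzyloxy)phenyl)propyl]-3,5-bis(methoxymethoxy)phenoxy}triisopropylsilane
Conditions: NaH, BnBr, n-Bu4NI (cat.), THF/DMF (10:1), 0 °C → rt
Reagents that add atoms: benzyl bromide BrCc1ccccc1
Why: Williamson etherification of the secondary alkoxide; iodide catalysis keeps the temperature low and DMF is kept to a minimum so that the aryl silyl ether is not cleaved; no bond at the stereocentre is broken.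

Step 5
Reactants: 11 (R)-{4-[2-(benzyloxy)-3-(3,4-bis(benzyloxy)phenyl)propyl]-3,5-bis(methoxymethoxy)phenoxy}triisopropylsilane
Product: 12 (R)-4-[2-(benzyloxy)-3-(3,4-bis(benzyloxy)phenyl)propyl]-3,5-bis(methoxymethoxy)phenol
Conditions: TBAF, THF, 0 °C
Reagents that add atoms: none
Why: Fluoride-mediated desilylation: the strong Si–F bond and the good phenoxide leaving group make the aryl silyl ether the only group attacked, while acetal and benzyl ethers are inert; O7 becomes the only free hydroxyl of the molecule.

Step 6
Reactants: 12 (R)-4-[2-(benzyloxy)-3-(3,4-bis(benzyloxy)phenyl)propyl]-3,5-bis(methoxymethoxy)phenol; 13 3,4,5-tris(benzyloxy)benzoic acid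
Product: 14 (R)-4-[2-(benzyloxy)-3-(3,4-bis(benzyloxy)phenyl)propyl]-3,5-bis(methoxymethoxy)phenyl 3,4,5-tris(benzyloxy)benzoate
Conditions: EDC·HCl, DMAP (0.2 equiv), CH2Cl2, 0 °C → rt
Reagents that add atoms: none
Why: Steglich esterification: the carbodiimide activates 13 and DMAP transfers the acyl group to the unhindered phenol; O7 is the only free hydroxyl and ring A is still symmetric, so the galloyl group can go nowhere else.

Step 7
Reactants: 14 (R)-4-[2-(benzyloxy)-3-(3,4-bis(benzyloxy)phenyl)propyl]-3,5-bis(methoxymethoxy)phenyl 3,4,5-tris(benzyloxy)benzoate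
Product: 16 (R)-4-[2-(benzyloxy)-3-(3,4-bis(benzyloxy)phenyl)propyl]-3,5-dihydroxyphenyl 3,4,5-tris(benzyloxy)benzoate, via bis(trimethylsilyl) ether 15 (not isolated)
Conditions: TMSOTf, 2,2'-bipyridyl, CH2Cl2, 0 °C → rt; then H2O
Reagents that add atoms: none
Why: Silyl triflate with 2,2'-bipyridyl converts aromatic methoxymethyl ethers into aryl trimethylsilyl ethers through a pyridinium-type intermediate under non-protic, only weakly acidic conditions, and water then hydrolyses the labile aryl silyl ethers; no free acid or alcohol is present that could transesterify the gallate, and benzyl ethers and the stereocentre are not affected.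

Step 8
Reactants: 16 (R)-4-[2-(benzyloxy)-3-(3,4-bis(benzyloxy)phenyl)propyl]-3,5-dihydroxyphenyl 3,4,5-tris(benzyloxy)benzoate
Product: 17 (2R,3S)-3-(benzyloxy)-2-[3,4-bis(benzyloxy)phenyl]-5-hydroxychroman-7-yl 3,4,5-tris(benzyloxy)benzoate
Conditions: divided cell, graphite anode, Pt cathode, n-Bu4NPF6 (0.1 M), HFIP/CH2Cl2 (1:4), AcOH in the catholyte, anode potential held at the foot of the first anodic wave of 16 (cyclic voltammetry), 2.0–2.2 F/mol, 0 °C
Reagents that add atoms: none
Why: Ring B, a 4-alkyl-1,2-dialkoxybenzene, should lose the first electron; its radical cation gives up a C2 proton (the C2–H bonds are benzylic to ring B only), the benzylic radical is oxidised at once, and the resulting cation is a para-quinone methide-type oxocarbenium ion with the charge shared by C2, C1′ and O4′, while the protons are reduced to H2 at the cathode. The closest known reaction type is the anodic or quinone-mediated oxidation of 4-alkoxybenzylic C–H bonds with capture by a tethered oxygen nucleophile, of which the closure of 1-(2-hydroxyphenyl)-3-arylpropanes to 2-arylchromans is the nearest relative. Ring C closes in a 6-exo-trig mode, the phenol oxygen attacking C2 of the exocyclic C2=C1′ bond through a half-chair. C2 is set by the C3 stereocentre: allylic 1,3-strain places C3–H near the plane of the quinoid ring and the benzyloxy group anti to the incoming oxygen, so aryl and benzyloxy should end up trans and equatorial (2R,3S), with the cis epimer as the expected, separable minor product. C3 itself is not touched; its descriptor changes from R to S only because C2 gains oxygen and overtakes C4 in priority. The step needs site selectivity between ring B and ring A and between 16 and 17: ring A is meta-dioxygenated and carries the electron-poor acyloxy group, the phenols stay un-ionised in the acidic, base-free HFIP medium, the potential is held at the first wave, 17 bears an inductively withdrawing aryloxy group at C2, and the charge is limited to two electrons per molecule. No choice between the two phenols arises, because they are related by the local mirror plane of ring A, and the one that does not react becomes the 5-OH. HFIP stabilises the radical cation and the benzylic cation and, should it add to the cation, gives an ether that can re-ionise, so the intramolecular phenol remains the final trap.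

Step 9
Reactants: 17 (2R,3S)-3-(benzyloxy)-2-[3,4-bis(benzyloxy)phenyl]-5-hydroxychroman-7-yl 3,4,5-tris(benzyloxy)benzoate
Product: 18 (2R,3S)-2-(3,4-dihydroxyphenyl)-3,5-dihydroxychroman-7-yl 3,4,5-trihydroxybenzoate
Conditions: H2 (1 atm), Pd(OH)2/C, THF/MeOH, rt
Reagents that add atoms: none
Why: Heterogeneous hydrogenolysis of the five aryl benzyl ethers and the secondary benzyl ether under neutral conditions at ambient pressure; the aryl ester is inert to these conditions and the C2–O1 ether of a flavan-3-ol is far slower to cleave than O-benzyl groups, and neither stereocentre is involved.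

## Compound list

1 | 4-bromo-1,2-bis(benzyloxy)benzene | Brc1ccc(OCc2ccccc2)c(OCc2ccccc2)c1 | starting material
2 | (R)-epichlorohydrin | ClC[C@H]1CO1 | starting material
3 | 3,4-bis(benzyloxy)phenylmagnesium bromide | Br[Mg]c1ccc(OCc2ccccc2)c(OCc2ccccc2)c1 | intermediate
4 | (R)-1-[3,4-bis(benzyloxy)phenyl]-3-chloropropan-2-ol (formed as its magnesium alkoxide) | ClC[C@H](O)Cc1ccc(OCc2ccccc2)c(OCc2ccccc2)c1 | intermediate
5 | (R)-2-[3,4-bis(benzyloxy)benzyl]oxirane | C(c1ccc(OCc2ccccc2)c(OCc2ccccc2)c1)[C@@H]1CO1 | intermediate
6 | phloroglucinol | Oc1cc(O)cc(O)c1 | starting material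
7 | 5-(triisopropylsilyloxy)benzene-1,3-diol | Oc1cc(O)cc(O[Si](C(C)C)(C(C)C)C(C)C)c1 | intermediate
8 | [3,5-bis(methoxymethoxy)phenoxy]triisopropylsilane | COCOc1cc(OCOC)cc(O[Si](C(C)C)(C(C)C)C(C)C)c1 | intermediate
9 | 2,6-bis(methoxymethoxy)-4-(triisopropylsilyloxy)phenyllithium | COCOc1cc(O[Si](C(C)C)(C(C)C)C(C)C)cc(OCOC)c1[Li] | intermediate
10 | (R)-1-[3,4-bis(benzyloxy)phenyl]-3-[2,6-bis(methoxymethoxy)-4-(triisopropylsilyloxy)phenyl]propan-2-ol | COCOc1cc(O[Si](C(C)C)(C(C)C)C(C)C)cc(OCOC)c1C[C@H](O)Cc1ccc(OCc2ccccc2)c(OCc2ccccc2)c1 | intermediate
11 | (R)-{4-[2-(benzyloxy)-3-(3,4-bis(benzyloxy)phenyl)propyl]-3,5-bis(methoxymethoxy)phenoxy}triisopropylsilane | COCOc1cc(O[Si](C(C)C)(C(C)C)C(C)C)cc(OCOC)c1C[C@H](OCc1ccccc1)Cc1ccc(OCc2ccccc2)c(OCc2ccccc2)c1 | intermediate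
12 | (R)-4-[2-(benzyloxy)-3-(3,4-bis(benzyloxy)phenyl)propyl]-3,5-bis(methoxymethoxy)phenol | COCOc1cc(O)cc(OCOC)c1C[C@H](OCc1ccccc1)Cc1ccc(OCc2ccccc2)c(OCc2ccccc2)c1 | intermediate
13 | 3,4,5-tris(benzyloxy)benzoic acid | OC(=O)c1cc(OCc2ccccc2)c(OCc2ccccc2)c(OCc2ccccc2)c1 | starting material
14 | (R)-4-[2-(benzyloxy)-3-(3,4-bis(benzyloxy)phenyl)propyl]-3,5-bis(methoxymethoxy)phenyl 3,4,5-tris(benzyloxy)benzoate | O=C(Oc1cc(OCOC)c(C[C@H](OCc2ccccc2)Cc2ccc(OCc3ccccc3)c(OCc3ccccc3)c2)c(OCOC)c1)c1cc(OCc2ccccc2)c(OCc2ccccc2)c(OCc2ccccc2)c1 | intermediate
15 | (R)-4-[2-(benzyloxy)-3-(3,4-bis(benzyloxy)phenyl)propyl]-3,5-bis(trimethylsilyloxy)phenyl 3,4,5-tris(benzyloxy)benzoate | O=C(Oc1cc(O[Si](C)(C)C)c(C[C@H](OCc2ccccc2)Cc2ccc(OCc3ccccc3)c(OCc3ccccc3)c2)c(O[Si](C)(C)C)c1)c1cc(OCc2ccccc2)c(OCc2ccccc2)c(OCc2ccccc2)c1 | intermediate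
16 | (R)-4-[2-(benzyloxy)-3-(3,4-bis(benzyloxy)phenyl)propyl]-3,5-dihydroxyphenyl 3,4,5-tris(benzyloxy)benzoate | O=C(Oc1cc(O)c(C[C@H](OCc2ccccc2)Cc2ccc(OCc3ccccc3)c(OCc3ccccc3)c2)c(O)c1)c1cc(OCc2ccccc2)c(OCc2ccccc2)c(OCc2ccccc2)c1 | intermediate
17 | (2R,3S)-3-(benzyloxy)-2-[3,4-bis(benzyloxy)phenyl]-5-hydroxychroman-7-yl 3,4,5-tris(benzyloxy)benzoate | O=C(Oc1cc(O)c2c(c1)O[C@H](c1ccc(OCc3ccccc3)c(OCc3ccccc3)c1)[C@@H](OCc1ccccc1)C2)c1cc(OCc2ccccc2)c(OCc2ccccc2)c(OCc2ccccc2)c1 | intermediate
18 | (2R,3S)-2-(3,4-dihydroxyphenyl)-3,5-dihydroxychroman-7-yl 3,4,5-trihydroxybenzoate | O=C(Oc1cc(O)c2c(c1)O[C@H](c1ccc(O)c(O)c1)[C@@H](O)C2)c1cc(O)c(O)c(O)c1 | target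

## Step count and least certain steps

Total step count: 9. Longest linear sequence: 8 (steps 2 to 9 from 6, or step 1 and steps 3 to 9 from 1).

**Step 8 (key step).** The gap in oxidation potential between ring B and the free 2-alkylresorcinol ring A is expected to be small. The most likely failures are:
- electron loss from ring A, or from a phenolate if base builds up, followed by oxidation at C4 or oxidative coupling of ring A;
- further oxidation of the product, since 17 still carries ring B and an activated C2–H;
- loss of the C3 proton from the cation instead of ring closure;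
- insufficient facial selectivity at C2.

The fallback separates oxidation from ring closure and oxidises while the phenols are still masked. It sets out from 14. DDQ in CH2Cl2/AcOH (benzylic acetoxylation of a 3,4-dialkoxyphenylalkane, a known reaction type in which the acyloxy group protects the product against a second oxidation) should give 4-[(2S,3RS)-3-acetoxy-2-(benzyloxy)-3-[3,4-bis(benzyloxy)phenyl]propyl]-3,5-bis(methoxymethoxy)phenyl 3,4,5-tris(benzyloxy)benzoate F1 as a mixture of C2 epimers. Brief treatment of F1 with HCl in 2-propanol/CH2Cl2 should then remove the acetals and ionise the benzylic acetate, so that the freed phenol closes ring C in an acid-mediated SN1 cyclisation of the kind long used for flavan-3-ols. Facial selectivity is again set by C3, now under reversible conditions. The fallback returns to the route at 17.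

**Step 7.** Two acetals flanked by the side chain must be cleaved next to an aryl ester on an electron-rich ring. Possible failures are acyl loss or acyl transfer, alkylation of ring A by the liberated methoxymethyl electrophile, and incomplete cleavage. The fallback moves acetal cleavage ahead of esterification and carries the phenols as allyl ethers, which come off under neutral conditions. It sets out from 11:
- HCl in MeOH/THF should give (R)-2-[2-(benzyloxy)-3-(3,4-bis(benzyloxy)phenyl)propyl]-5-(triisopropylsilyloxy)benzene-1,3-diol F2; the aryl silyl ether is expected to survive.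
- Allyl bromide and K2CO3 in acetone give (R)-{3,5-bis(allyloxy)-4-[2-(benzyloxy)-3-(3,4-bis(benzyloxy)phenyl)propyl]phenoxy}triisopropylsilane F3.
- TBAF gives (R)-3,5-bis(allyloxy)-4-[2-(benzyloxy)-3-(3,4-bis(benzyloxy)phenyl)propyl]phenol F4.
- Steglich esterification with 13 gives (R)-3,5-bis(allyloxy)-4-[2-(benzyloxy)-3-(3,4-bis(benzyloxy)phenyl)propyl]phenyl 3,4,5-tris(benzyloxy)benzoate F5.
- Deallylation with Pd(PPh3)4 (zerovalent palladium) and PhSiH3 returns to the route at 16.

**Step 3.** The aryllithium is hindered and internally chelated. If its attack is slow, Lewis acid-induced rearrangement of epoxide 5, or consumption of 9 by BF3, can outrun the opening. The fallback reverses the order of fragment union so that the hindered nucleophile meets the smallest possible epoxide. It sets out from 8: 9 is generated as before and treated with (S)-epichlorohydrin F6 and BF3·OEt2 at −78 °C to give (S)-1-chloro-3-[2,6-bis(methoxymethoxy)-4-(triisopropylsilyloxy)phenyl]propan-2-ol F7. NaH in THF closes it to (S)-2-[2,6-bis(methoxymethoxy)-4-(triisopropylsilyloxy)benzyl]oxirane F8. The unhindered Grignard reagent 3 with catalytic CuI then opens F8 at its CH2 terminus. The opposite enantiomer of the three-carbon unit is needed because the two aryl groups now enter in reverse order. The fallback returns to the route at 10.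

## Further compounds

F1 | step 8 | 4-[(2S,3RS)-3-acetoxy-2-(benzyloxy)-3-[3,4-bis(benzyloxy)phenyl]propyl]-3,5-bis(methoxymethoxy)phenyl 3,4,5-tris(benzyloxy)benzoate | O=C(Oc1cc(OCOC)c(C[C@H](OCc2ccccc2)C(OC(C)=O)c2ccc(OCc3ccccc3)c(OCc3ccccc3)c2)c(OCOC)c1)c1cc(OCc2ccccc2)c(OCc2ccccc2)c(OCc2ccccc2)c1
F2 | step 7 | (R)-2-[2-(benzyloxy)-3-(3,4-bis(benzyloxy)phenyl)propyl]-5-(triisopropylsilyloxy)benzene-1,3-diol | CC(C)[Si](Oc1cc(O)c(C[C@H](OCc2ccccc2)Cc2ccc(OCc3ccccc3)c(OCc3ccccc3)c2)c(O)c1)(C(C)C)C(C)C
F3 | step 7 | (R)-{3,5-bis(allyloxy)-4-[2-(benzyloxy)-3-(3,4-bis(benzyloxy)phenyl)propyl]phenoxy}triisopropylsilane | CC(C)[Si](Oc1cc(OCC=C)c(C[C@H](OCc2ccccc2)Cc2ccc(OCc3ccccc3)c(OCc3ccccc3)c2)c(OCC=C)c1)(C(C)C)C(C)C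
F4 | step 7 | (R)-3,5-bis(allyloxy)-4-[2-(benzyloxy)-3-(3,4-bis(benzyloxy)phenyl)propyl]phenol | Oc1cc(OCC=C)c(C[C@H](OCc2ccccc2)Cc2ccc(OCc3ccccc3)c(OCc3ccccc3)c2)c(OCC=C)c1
F5 | step 7 | (R)-3,5-bis(allyloxy)-4-[2-(benzyloxy)-3-(3,4-bis(benzyloxy)phenyl)propyl]phenyl 3,4,5-tris(benzyloxy)benzoate | O=C(Oc1cc(OCC=C)c(C[C@H](OCc2ccccc2)Cc2ccc(OCc3ccccc3)c(OCc3ccccc3)c2)c(OCC=C)c1)c1cc(OCc2ccccc2)c(OCc2ccccc2)c(OCc2ccccc2)c1
F6 | step 3 | (S)-epichlorohydrin (purchased enantiomer of 2) | ClC[C@@H]1CO1
F7 | step 3 | (S)-1-chloro-3-[2,6-bis(methoxymethoxy)-4-(triisopropylsilyloxy)phenyl]propan-2-ol | ClC[C@@H](O)Cc1c(OCOC)cc(O[Si](C(C)C)(C(C)C)C(C)C)cc1OCOC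
F8 | step 3 | (S)-2-[2,6-bis(methoxymethoxy)-4-(triisopropylsilyloxy)benzyl]oxirane | COCOc1cc(O[Si](C(C)C)(C(C)C)C(C)C)cc(OCOC)c1C[C@H]1CO1
A1 | alternative 1 | 2-[2,6-bis(methoxymethoxy)-4-(triisopropylsilyloxy)benzyl]-4,4,5,5-tetramethyl-1,3,2-dioxaborolane | COCOc1cc(O[Si](C(C)C)(C(C)C)C(C)C)cc(OCOC)c1CB1OC(C)(C)C(C)(C)O1
A2 | alternative 1 | vinyllithium | [Li]C=C
A3 | alternative 1 | 3,4-bis(benzyloxy)phenyl trifluoromethanesulfonate | O=S(=O)(Oc1ccc(OCc2ccccc2)c(OCc2ccccc2)c1)C(F)(F)F
A4 | alternative 1 | 2-{(R)-1-[3,4-bis(benzyloxy)phenyl]-3-[2,6-bis(methoxymethoxy)-4-(triisopropylsilyloxy)phenyl]propan-2-yl}-4,4,5,5-tetramethyl-1,3,2-dioxaborolane | COCOc1cc(O[Si](C(C)C)(C(C)C)C(C)C)cc(OCOC)c1C[C@H](B1OC(C)(C)C(C)(C)O1)Cc1ccc(OCc2ccccc2)c(OCc2ccccc2)c1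
A5 | alternative 2 | 3-[(4-methoxybenzyl)oxy]cyclobut-2-en-1-one | COc1ccc(COC2=CC(=O)C2)cc1
A6 | alternative 2 | {[(4S,5S)-4-(benzyloxy)-5-[3,4-bis(benzyloxy)phenyl]-5-(triethylsilyloxy)pent-1-yn-1-yl]oxy}triisopropylsilane | CC(C)[Si](OC#CC[C@H](OCc1ccccc1)[C@@H](O[Si](CC)(CC)CC)c1ccc(OCc2ccccc2)c(OCc2ccccc2)c1)(C(C)C)C(C)C
A7 | alternative 2 | 2-[(2S,3S)-2-(benzyloxy)-3-[3,4-bis(benzyloxy)phenyl]-3-(triethylsilyloxy)propyl]-5-[(4-methoxybenzyl)oxy]-3-(triisopropylsilyloxy)phenol (threo) | COc1ccc(COc2cc(O)c(C[C@H](OCc3ccccc3)[C@@H](O[Si](CC)(CC)CC)c3ccc(OCc4ccccc4)c(OCc4ccccc4)c3)c(O[Si](C(C)C)(C(C)C)C(C)C)c2)cc1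
A8 | alternative 3 | 3-(benzyloxy)-2-(hydroxymethyl)-5-(triisopropylsilyloxy)phenol | OCc1c(O)cc(O[Si](C(C)C)(C(C)C)C(C)C)cc1OCc1ccccc1
A9 | alternative 3 | 5-(benzyloxy)-6-methylidene-3-(triisopropylsilyloxy)cyclohexa-2,4-dien-1-one | C=C1C(=O)C=C(O[Si](C(C)C)(C(C)C)C(C)C)C=C1OCc1ccccc1
A10 | alternative 3 | (E)-{2-[3,4-bis(benzyloxy)phenyl]ethenyl}dimethyl(phenyl)silane | C[Si](C)(/C=C/c1ccc(OCc2ccccc2)c(OCc2ccccc2)c1)c1ccccc1
A11 | alternative 3 | (2R,3S)-5-(benzyloxy)-2-[3,4-bis(benzyloxy)phenyl]-3-[dimethyl(phenyl)silyl]-7-(triisopropylsilyloxy)chroman | CC(C)[Si](C(C)C)(C(C)C)Oc1cc(OCc3ccccc3)c2c(c1)O[C@H](c1ccc(OCc3ccccc3)c(OCc3ccccc3)c1)[C@@H]([Si](C)(C)c1ccccc1)C2
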